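**Plan**

- Numbering (germacrane): lactone O–C6, ring-fusion C7, C8 (O-angeloyl), C9H2, C10(Me)–C1 oxirane, C2–C3 oxirane, C4(C15H2OH)=C5; lactone carbons C11 (α), C12 (C=O), C13 (=CH2).
- Cuts, in retrosynthetic order: C11=C13 (olefination of an α-phosphono lactone), the C15 silyl ether, the C2–C3 oxirane, C2=C3 (ring-closing metathesis of the ten-membered ring), the angelate, C7–C11 (key), O6–C12, the C7–C8 oxirane and C6–C7. This leaves a C7–C2 vinyl-oxirane vinyl iodide and a C6–C3 dienal.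
- Forward: the fragments are joined at C6–C7, the γ-lactone is closed first at C7–C11, then the carbocycle at C2=C3; the C2–C3 oxirane and the C13 methylene come last.
- Enabling feature: C7 lies between the oxygen-bearing C6 and C8, with C7–C11 anti to C8–O. The lactone ring plus C8–O is therefore a 2,3-epoxy alcohol (C6–OH, C7–C8 oxirane) opened at C7 by a two-carbon unit delivered from O6.
- Stereochemistry: C10/C1 by Shi epoxidation of a ring-derived Z diene; C7/C8 by Sharpless epoxidation, which also resolves C6; C6 by Mitsunobu inversion; C7 by SN2 inversion in the key step; C2/C3 by catalyst-controlled epoxidation anti to the C1–C10 oxirane; the C4=C5 geometry by trans-hydroalumination/iodination and Stille coupling.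

Key step: step 12

Remark: 1 and 7 are taken as purchased compounds; atoms are cited by the germacrane numbers given above.

**Route**

Step 1
Reactants: 1 4-methyl-5,6-dihydro-2H-pyran-2-one
Product: 2 4-methyl-5,6-dihydro-2H-pyran-2-ol (lactol)
Conditions: i-Bu2AlH (1.1 equiv), CH2Cl2, −78 °C; aqueous tartrate work-up
Reagents that add atoms: none
Why: Lactone-to-lactol reduction with i-Bu2AlH should stop at the lactol because the aluminium hemiacetal survives at −78 °C, and the ring keeps the C1=C10 alkene Z.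

Step 2
Reactants: 2 4-methyl-5,6-dihydro-2H-pyran-2-ol
Product: 3 (3Z)-3-methylhexa-3,5-dien-1-ol
Conditions: Ph3PCH3Br, t-BuOK, THF, 0 to 23 °C
Reagents that add atoms: methyltriphenylphosphonium bromide, C[P+](c1ccccc1)(c1ccccc1)c1ccccc1.[Br-]
Why: Wittig methylenation of the ring-opened hydroxy-enal tautomer of the lactol should turn C2 into the terminal vinyl group while the Z geometry fixed by the former ring is kept.

Step 3
Reactants: 3 (3Z)-3-methylhexa-3,5-dien-1-ol
Product: 4 2-[(2S,3R)-3-ethenyl-2-methyloxiran-2-yl]ethan-1-ol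
Conditions: D-fructose-derived Shi ketone (30 mol%), KHSO5 (as 2KHSO5·KHSO4·K2SO4), K2CO3, Bu4NHSO4, MeCN/dimethoxymethane/aqueous buffer pH 10.5, 0 °C
Reagents that add atoms: potassium peroxymonosulfate, [K+].[O-]S(=O)(=O)OO
Why: In the Shi asymmetric epoxidation the dioxirane should attack the more electron-rich trisubstituted alkene of the diene through the spiro transition state, which for this ketone delivers oxygen to the face that gives the 10S,1R vinyl oxirane.

Step 4
Reactants: 4 2-[(2S,3R)-3-ethenyl-2-methyloxiran-2-yl]ethan-1-ol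
Product: 5 2-[(2S,3R)-3-ethenyl-2-methyloxiran-2-yl]acetaldehyde
Conditions: Dess–Martin periodinane, NaHCO3, CH2Cl2, 0 °C; used crude
Reagents that add atoms: none
Why: Dess–Martin oxidation under bicarbonate buffering is near neutral and should spare both the oxirane and the elimination-prone β,γ-epoxy aldehyde.

Step 5
Reactants: 5 2-[(2S,3R)-3-ethenyl-2-methyloxiran-2-yl]acetaldehyde
Product: 6 (2S,3R)-3-ethenyl-2-[(2E)-3-iodoprop-2-en-1-yl]-2-methyloxirane
Conditions: CrCl2, CHI3, THF, 0 °C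
Reagents that add atoms: iodoform, IC(I)I
Why: In the Takai olefination the geminal dichromium species from CHI3 and CrCl2 adds to the aldehyde and eliminates to the E vinyl iodide under non-basic conditions.

Step 6
Reactants: 7 4-[(tert-butyldimethylsilyl)oxy]but-2-yn-1-ol
Product: 9 (2Z)-4-[(tert-butyldimethylsilyl)oxy]-3-iodobut-2-en-1-ol, via cyclic vinylalanate 8 (not isolated)
Conditions: NaAlH2(OCH2CH2OMe)2, THF, 0 °C; then I2, −78 °C
Reagents that add atoms: iodine, II
Why: Hydroxyl-directed trans-hydroalumination of the propargylic alcohol places hydride on C5 and aluminium on C4 in the five-membered alanate 8, and iodinolysis with retention should give the iodide cis to C6.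

Step 7
Reactants: 9 (2Z)-4-[(tert-butyldimethylsilyl)oxy]-3-iodobut-2-en-1-ol
Product: 10 (2E)-3-{[(tert-butyldimethylsilyl)oxy]methyl}penta-2,4-dien-1-ol
Conditions: Bu3SnCH=CH2, Pd(PPh3)4 (5 mol%), CuI (10 mol%), DMF, 23 °C
Reagents that add atoms: tributyl(vinyl)stannane, C=C[Sn](CCCC)(CCCC)CCCC
Why: Stille coupling proceeds with retention of alkene geometry and should install C3 as a vinyl group cis to C6, which completes the C4=C5 unit with the ring-cis arrangement.

Step 8
Reactants: 10 (2E)-3-{[(tert-butyldimethylsilyl)oxy]methyl}penta-2,4-dien-1-ol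
Product: 11 (2E)-3-{[(tert-butyldimethylsilyl)oxy]methyl}penta-2,4-dienal
Conditions: MnO2, CH2Cl2, 23 °C; used at once
Reagents that add atoms: none
Why: Allylic oxidation with MnO2 is neutral and should give the dienal without scrambling the alkene geometry.

Step 9
Reactants: 6 (2S,3R)-3-ethenyl-2-[(2E)-3-iodoprop-2-en-1-yl]-2-methyloxirane; 11 (2E)-3-{[(tert-butyldimethylsilyl)oxy]methyl}penta-2,4-dienal
Product: 12 (2E,5E)-6-{[(tert-butyldimethylsilyl)oxy]methyl}-1-[(2S,3R)-3-ethenyl-2-methyloxiran-2-yl]octa-2,5,7-trien-4-ol (both epimers at the carbinol carbon C6)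
Conditions: CrCl2, NiCl2 (1 mol%), DMSO, 23 °C
Reagents that add atoms: none
Why: In the Nozaki–Hiyama–Kishi coupling the alkenylchromium formed from 6 with retention of E geometry adds 1,2 to the aldehyde and forms the C6–C7 bond, with C6 formed without control.

Step 10
Reactants: 12 (2E,5E)-6-{[(tert-butyldimethylsilyl)oxy]methyl}-1-[(2S,3R)-3-ethenyl-2-methyloxiran-2-yl]octa-2,5,7-trien-4-ol
Product: 13 (1R,2E)-3-{[(tert-butyldimethylsilyl)oxy]methyl}-1-[(2R,3R)-3-{[(2S,3R)-3-ethenyl-2-methyloxiran-2-yl]methyl}oxiran-2-yl]penta-2,4-dien-1-ol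
Conditions: Ti(OiPr)4 (10 mol%), D-(−)-diisopropyl tartrate (15 mol%), t-BuOOH (0.6 equiv), 4 Å molecular sieves, CH2Cl2, −20 °C
Reagents that add atoms: tert-butyl hydroperoxide, CC(C)(C)OO
Why: Sharpless asymmetric epoxidation run as a kinetic resolution should epoxidise only the 6S epimer, on the face that gives the erythro 7R,8R oxirane, while the 6R epimer and the cis-substituted C4=C5 alkene react slowly and are left behind.

Step 11
Reactants: 13 (1R,2E)-3-{[(tert-butyldimethylsilyl)oxy]methyl}-1-[(2R,3R)-3-{[(2S,3R)-3-ethenyl-2-methyloxiran-2-yl]methyl}oxiran-2-yl]penta-2,4-dien-1-ol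
Product: 14 (1S,2E)-3-{[(tert-butyldimethylsilyl)oxy]methyl}-1-[(2S,3R)-3-{[(2S,3R)-3-ethenyl-2-methyloxiran-2-yl]methyl}oxiran-2-yl]penta-2,4-dien-1-yl 2-(diethoxyphosphoryl)acetate
Conditions: (EtO)2P(O)CH2CO2H, PPh3, DIAD, toluene, 0 °C
Reagents that add atoms: diethylphosphonoacetic acid, CCOP(=O)(OCC)CC(=O)O
Why: Mitsunobu esterification with the acidic phosphonoacetic acid inverts C6 by SN2 displacement of the oxyphosphonium ion and should give the threo epoxy ester with the C6 configuration of the target.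

Step 12
Reactants: 14 (1S,2E)-3-{[(tert-butyldimethylsilyl)oxy]methyl}-1-[(2S,3R)-3-{[(2S,3R)-3-ethenyl-2-methyloxiran-2-yl]methyl}oxiran-2-yl]penta-2,4-dien-1-yl 2-(diethoxyphosphoryl)acetate
Product: 16 diethyl {(4R,5S)-5-[(1E)-2-{[(tert-butyldimethylsilyl)oxy]methyl}buta-1,3-dien-1-yl]-4-{(1R)-2-[(2S,3R)-3-ethenyl-2-methyloxiran-2-yl]-1-hydroxyethyl}-2-oxooxolan-3-yl}phosphonate (both C11 epimers), via sodium enolate 15 (not isolated)
Conditions: NaH, THF, 0 to 45 °C; then AcOH
Reagents that add atoms: none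
Why: NaH removes the phosphonoacetate proton and the enolate carbon C11, held by the O6 ester tether, attacks C7 of the C7–C8 oxirane opposite to its C–O bond, so that release of the oxirane strain pays for the C7–C11 bond and frees the C8 oxygen. The reaction type is the intramolecular C-alkylation of a stabilised ester enolate by an epoxide (Stork-type epoxide cyclisation), run through the ester tether that closes α-phosphono lactones in telescoped intramolecular Michael/olefination sequences, with the regiochemistry of the base-mediated closure of 2,3-epoxy-alcohol carbamates at the proximal carbon. The γ-lactone closes 5-exo-tet, and the 6-endo path to C8 has the poorer collinear approach and is not expected. C7 is set by SN2 inversion of the Sharpless-derived oxirane carbon while C6 and C8 keep their C–O bonds, so the cis C6/C7 and anti C7–C11/C8–O relations of the target follow from the threo ester; C11 forms as both epimers, which is without consequence because it becomes sp2 in step 17. The step needs chemoselectivity against the C1–C10 vinyl oxirane, which C11 could reach only through an eight-membered transition state, and against migration of the lactone to O8, which should be checked because the C8 alkoxide is at once protonated by the more acidic phosphono-lactone C–H and the resulting enolate 15 is inert until the acetic acid quench.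

Step 13
Reactants: 16 diethyl {(4R,5S)-5-[(1E)-2-{[(tert-butyldimethylsilyl)oxy]methyl}buta-1,3-dien-1-yl]-4-{(1R)-2-[(2S,3R)-3-ethenyl-2-methyloxiran-2-yl]-1-hydroxyethyl}-2-oxooxolan-3-yl}phosphonate
Product: 17 diethyl {(4R,5S)-5-[(1E)-2-{[(tert-butyldimethylsilyl)oxy]methyl}buta-1,3-dien-1-yl]-4-[(1R)-2-[(2S,3R)-3-ethenyl-2-methyloxiran-2-yl]-1-{[(2Z)-2-methylbut-2-enoyl]oxy}ethyl]-2-oxooxolan-3-yl}phosphonate
Conditions: angelic acid, 2,4,6-Cl3C6H2COCl, Et3N, toluene, 23 °C; then 16, 75 °C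
Reagents that add atoms: angelic acid, C/C=C(/C)C(=O)O
Why: Yamaguchi-type acylation with the preformed angelic 2,4,6-trichlorobenzoic mixed anhydride, without a nucleophilic amine catalyst, should esterify the hindered C8 hydroxyl without isomerising the angelate to the tiglate.

Step 14
Reactants: 17 diethyl {(4R,5S)-5-[(1E)-2-{[(tert-butyldimethylsilyl)oxy]methyl}buta-1,3-dien-1-yl]-4-[(1R)-2-[(2S,3R)-3-ethenyl-2-methyloxiran-2-yl]-1-{[(2Z)-2-methylbut-2-enoyl]oxy}ethyl]-2-oxooxolan-3-yl}phosphonate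
Product: 18 diethyl [(1R,6S,7R,8R,10S)-8-angeloyloxy-15-(tert-butyldimethylsilyloxy)-1,10-epoxygermacra-2Z,4-dien-12,6-olid-11-yl]phosphonate (C3 and C6 cis on C4=C5; both C11 epimers)
Conditions: second-generation Grubbs catalyst (H2IMes)(PCy3)Cl2Ru=CHPh (10 mol%), toluene (1 mM), 80 °C
Reagents that add atoms: none
Why: Ring-closing metathesis of the two monosubstituted alkenes, held cis on the lactone and pre-bent by the cis oxirane and the C4=C5 alkene, should close the ten-membered ring, whose strain allows only the Z C2=C3 alkene, with the trisubstituted alkenes and the phosphonate as spectators.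

Step 15
Reactants: 18 diethyl [(1R,6S,7R,8R,10S)-8-angeloyloxy-15-(tert-butyldimethylsilyloxy)-1,10-epoxygermacra-2Z,4-dien-12,6-olid-11-yl]phosphonate
Product: 19 diethyl [(1R,2S,3S,6S,7R,8R,10S)-8-angeloyloxy-15-(tert-butyldimethylsilyloxy)-1,10:2,3-diepoxygermacr-4Z-en-12,6-olid-11-yl]phosphonate
Conditions: (S,S)-[N,N'-bis(3,5-di-tert-butylsalicylidene)cyclohexane-1,2-diaminato]MnCl (5 mol%), N-methylmorpholine N-oxide, mCPBA, CH2Cl2, −78 °C
Reagents that add atoms: 3-chloroperoxybenzoic acid, OOC(=O)c1cccc(Cl)c1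
Why: In the Jacobsen–Katsuki epoxidation the oxomanganese salen oxidant should prefer the conjugated cis-disubstituted C2=C3 alkene over the trisubstituted C4=C5 alkene (deactivated by two allylic C–O bonds and shielded by the silyloxymethyl group), and the (S,S) catalyst together with approach anti to the C1–C10 oxirane oxygen sets 2S,3S.

Step 16
Reactants: 19 diethyl [(1R,2S,3S,6S,7R,8R,10S)-8-angeloyloxy-15-(tert-butyldimethylsilyloxy)-1,10:2,3-diepoxygermacr-4Z-en-12,6-olid-11-yl]phosphonate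
Product: 20 diethyl [(1R,2S,3S,6S,7R,8R,10S)-8-angeloyloxy-1,10:2,3-diepoxy-15-hydroxygermacr-4Z-en-12,6-olid-11-yl]phosphonate
Conditions: Bu4NF, AcOH (1:1), THF, 0 °C
Reagents that add atoms: none
Why: Fluoride-mediated desilylation cleaves the primary silyl ether while the acetic acid buffer should protect the oxiranes, the angelate and the lactone.

Step 17
Reactants: 20 diethyl [(1R,2S,3S,6S,7R,8R,10S)-8-angeloyloxy-1,10:2,3-diepoxy-15-hydroxygermacr-4Z-en-12,6-olid-11-yl]phosphonate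
Product: 21 (1R,2S,3S,6S,7R,8R,10S)-8-angeloyloxy-1,10:2,3-diepoxy-15-hydroxygermacra-4Z,11(13)-dien-12,6-olide (CNP0157626.1)
Conditions: K2CO3, 37% aqueous HCHO, THF, 0 to 23 °C
Reagents that add atoms: formaldehyde, C=O
Why: Horner–Wadsworth–Emmons olefination of the phosphonate-stabilised lactone carbanion with formaldehyde under mild carbonate conditions removes the phosphonate helper and should create the exocyclic C11=C13 methylene of the target.

**Compound list**

1 | 4-methyl-5,6-dihydro-2H-pyran-2-one | CC1=CC(=O)OCC1 | starting material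
2 | 4-methyl-5,6-dihydro-2H-pyran-2-ol | CC1=CC(O)OCC1 | intermediate
3 | (3Z)-3-methylhexa-3,5-dien-1-ol | OCC/C(C)=C\C=C | intermediate
4 | 2-[(2S,3R)-3-ethenyl-2-methyloxiran-2-yl]ethan-1-ol | C=C[C@H]1O[C@@]1(C)CCO | intermediate
5 | 2-[(2S,3R)-3-ethenyl-2-methyloxiran-2-yl]acetaldehyde | C=C[C@H]1O[C@@]1(C)CC=O | intermediate
6 | (2S,3R)-3-ethenyl-2-[(2E)-3-iodoprop-2-en-1-yl]-2-methyloxirane | C=C[C@H]1O[C@@]1(C)C/C=C/I | intermediate
7 | 4-[(tert-butyldimethylsilyl)oxy]but-2-yn-1-ol | OCC#CCO[Si](C)(C)C(C)(C)C | starting material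
8 | cyclic sodium vinylalanate (five-membered ring Al–O–CH2–CH=C, Al on the carbon bearing CH2OTBS, two 2-methoxyethoxy groups on Al) | [Na+].COCCO[Al-]1(OCCOC)OCC=C1CO[Si](C)(C)C(C)(C)C | intermediate
9 | (2Z)-4-[(tert-butyldimethylsilyl)oxy]-3-iodobut-2-en-1-ol | OC/C=C(\I)CO[Si](C)(C)C(C)(C)C | intermediate
10 | (2E)-3-{[(tert-butyldimethylsilyl)oxy]methyl}penta-2,4-dien-1-ol | OC/C=C(\C=C)CO[Si](C)(C)C(C)(C)C | intermediate
11 | (2E)-3-{[(tert-butyldimethylsilyl)oxy]methyl}penta-2,4-dienal | O=C/C=C(\C=C)CO[Si](C)(C)C(C)(C)C | intermediate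
12 | (2E,5E)-6-{[(tert-butyldimethylsilyl)oxy]methyl}-1-[(2S,3R)-3-ethenyl-2-methyloxiran-2-yl]octa-2,5,7-trien-4-ol, both C-4 (C6) epimers | C=C/C(CO[Si](C)(C)C(C)(C)C)=C\C(O)/C=C/C[C@]1(C)O[C@@H]1C=C | intermediate
13 | (1R,2E)-3-{[(tert-butyldimethylsilyl)oxy]methyl}-1-[(2R,3R)-3-{[(2S,3R)-3-ethenyl-2-methyloxiran-2-yl]methyl}oxiran-2-yl]penta-2,4-dien-1-ol (erythro epoxy alcohol) | C=C/C(CO[Si](C)(C)C(C)(C)C)=C\[C@@H](O)[C@H]1O[C@@H]1C[C@]1(C)O[C@@H]1C=C | intermediate
14 | (1S,2E)-3-{[(tert-butyldimethylsilyl)oxy]methyl}-1-[(2S,3R)-3-{[(2S,3R)-3-ethenyl-2-methyloxiran-2-yl]methyl}oxiran-2-yl]penta-2,4-dien-1-yl 2-(diethoxyphosphoryl)acetate (threo epoxy ester) | C=C/C(CO[Si](C)(C)C(C)(C)C)=C\[C@H](OC(=O)CP(=O)(OCC)OCC)[C@H]1O[C@@H]1C[C@]1(C)O[C@@H]1C=C | intermediate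
15 | sodium enolate of 16 (C11=C12–O−, free C8 hydroxyl) | [Na+].CCOP(=O)(OCC)C1=C([O-])O[C@@H](/C=C(\C=C)CO[Si](C)(C)C(C)(C)C)[C@H]1[C@H](O)C[C@]2(C)O[C@@H]2C=C | intermediate
16 | diethyl {(4R,5S)-5-[(1E)-2-{[(tert-butyldimethylsilyl)oxy]methyl}buta-1,3-dien-1-yl]-4-{(1R)-2-[(2S,3R)-3-ethenyl-2-methyloxiran-2-yl]-1-hydroxyethyl}-2-oxooxolan-3-yl}phosphonate, both C11 epimers | CCOP(=O)(OCC)C1C(=O)O[C@@H](/C=C(\C=C)CO[Si](C)(C)C(C)(C)C)[C@H]1[C@H](O)C[C@]2(C)O[C@@H]2C=C | intermediate
17 | 8-O-angelate of 16: diethyl {(4R,5S)-5-[(1E)-2-{[(tert-butyldimethylsilyl)oxy]methyl}buta-1,3-dien-1-yl]-4-[(1R)-2-[(2S,3R)-3-ethenyl-2-methyloxiran-2-yl]-1-{[(2Z)-2-methylbut-2-enoyl]oxy}ethyl]-2-oxooxolan-3-yl}phosphonate | CCOP(=O)(OCC)C1C(=O)O[C@@H](/C=C(\C=C)CO[Si](C)(C)C(C)(C)C)[C@H]1[C@H](OC(=O)/C(C)=C\C)C[C@]2(C)O[C@@H]2C=C | intermediate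
18 | diethyl [(1R,6S,7R,8R,10S)-8-angeloyloxy-15-(tert-butyldimethylsilyloxy)-1,10-epoxygermacra-2Z,4-dien-12,6-olid-11-yl]phosphonate (C3 and C6 cis on C4=C5) | CCOP(=O)(OCC)C1C(=O)O[C@H]2/C=C(CO[Si](C)(C)C(C)(C)C)\C=C/[C@H]3O[C@@]3(C)C[C@@H](OC(=O)/C(C)=C\C)[C@@H]12 | intermediate
19 | diethyl [(1R,2S,3S,6S,7R,8R,10S)-8-angeloyloxy-15-(tert-butyldimethylsilyloxy)-1,10:2,3-diepoxygermacr-4Z-en-12,6-olid-11-yl]phosphonate | CCOP(=O)(OCC)C1C(=O)O[C@H]2/C=C(/CO[Si](C)(C)C(C)(C)C)[C@@H]3O[C@@H]3[C@H]3O[C@@]3(C)C[C@@H](OC(=O)/C(C)=C\C)[C@@H]12 | intermediate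
20 | diethyl [(1R,2S,3S,6S,7R,8R,10S)-8-angeloyloxy-1,10:2,3-diepoxy-15-hydroxygermacr-4Z-en-12,6-olid-11-yl]phosphonate | CCOP(=O)(OCC)C1C(=O)O[C@H]2/C=C(/CO)[C@@H]3O[C@@H]3[C@H]3O[C@@]3(C)C[C@@H](OC(=O)/C(C)=C\C)[C@@H]12 | intermediate
21 | (1R,2S,3S,6S,7R,8R,10S)-8-angeloyloxy-1,10:2,3-diepoxy-15-hydroxygermacra-4Z,11(13)-dien-12,6-olide | C=C1C(=O)O[C@H]2/C=C(/CO)[C@@H]3O[C@@H]3[C@H]3O[C@@]3(C)C[C@@H](OC(=O)/C(C)=C\C)[C@@H]12 | target

**Step count and risks**

Total steps: 17. Longest linear sequence: 14 (steps 1–5 and 9–17).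

Steps most likely to fail:

1. Step 12. The doubly stabilised enolate may be too weak a nucleophile for the internal oxirane, so that cleavage or migration of the ester outruns C–C bond formation. The fallback sets out from 13, closes the ring with an unstabilised ester enolate and brings the phosphonate in afterwards. Mitsunobu inversion of 13 with acetic acid should give the threo epoxy acetate F1. KN(SiMe3)2 in THF at −78 to −20 °C (Stork-type epoxy ester cyclisation) followed by Et3SiCl should give the 8-O-triethylsilyl lactone F2. LiN(i-Pr)2 and ClP(O)(OEt)2 convert it into the lactone enol phosphate F3, which a second equivalent of LiN(i-Pr)2 rearranges by 1,3-phosphorus shift to the silylated phosphono lactone F4. AcOH/THF/H2O removes the triethylsilyl group and returns to 16.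

2. Step 14. Intermolecular metathesis to oligomers, or failure of the ruthenium carbene to reach the second alkene across the fused lactone, may prevent closure of the ten-membered ring. The fallback sets out from 14 and closes the carbocycle before the lactone. Ring-closing metathesis of 14 under the conditions of step 14 should give the ten-membered epoxy phosphonoacetate F5. NaH in THF then closes the lactone inside the ring to the macrocyclic hydroxy phosphono lactone F6. Angeloylation as in step 13 returns to 18.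

3. Step 15. The oxidant may attack the trisubstituted C4=C5 alkene as well, or the wrong face of C2=C3. The fallback sets out from 18 and deactivates C4=C5 as an enal before epoxidation. Bu4NF/AcOH should give the allylic alcohol F7 and MnO2 the enal F8. Dimethyldioxirane in acetone at 0 °C then epoxidises the only electron-rich alkene left, C2=C3, anti to the neighbouring oxirane, to give the epoxy enal F9. NaBH4/CeCl3 in MeOH at −78 °C (Luche reduction) returns to 20.

Further compounds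
F1 | step 12 | (1S,2E)-3-{[(tert-butyldimethylsilyl)oxy]methyl}-1-[(2S,3R)-3-{[(2S,3R)-3-ethenyl-2-methyloxiran-2-yl]methyl}oxiran-2-yl]penta-2,4-dien-1-yl acetate | C=C/C(CO[Si](C)(C)C(C)(C)C)=C\[C@H](OC(C)=O)[C@H]1O[C@@H]1C[C@]1(C)O[C@@H]1C=C
F2 | step 12 | (4S,5S)-5-[(1E)-2-{[(tert-butyldimethylsilyl)oxy]methyl}buta-1,3-dien-1-yl]-4-{(1R)-2-[(2S,3R)-3-ethenyl-2-methyloxiran-2-yl]-1-[(triethylsilyl)oxy]ethyl}oxolan-2-one | C1C(=O)O[C@@H](/C=C(\C=C)CO[Si](C)(C)C(C)(C)C)[C@H]1[C@H](O[Si](CC)(CC)CC)C[C@]2(C)O[C@@H]2C=C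
F3 | step 12 | diethyl enol phosphate of F2 (C11=C12–O–P(O)(OEt)2) | C1=C(OP(=O)(OCC)OCC)O[C@@H](/C=C(\C=C)CO[Si](C)(C)C(C)(C)C)[C@H]1[C@H](O[Si](CC)(CC)CC)C[C@]2(C)O[C@@H]2C=C
F4 | step 12 | 8-O-triethylsilyl ether of 16 | CCOP(=O)(OCC)C1C(=O)O[C@@H](/C=C(\C=C)CO[Si](C)(C)C(C)(C)C)[C@H]1[C@H](O[Si](CC)(CC)CC)C[C@]2(C)O[C@@H]2C=C
F5 | step 14 | ten-membered epoxy phosphonoacetate: (1R,6S,7S,8R,10S)-15-(tert-butyldimethylsilyloxy)-1,10:7,8-diepoxy-cyclodeca-2Z,4-dien-6-yl 2-(diethoxyphosphoryl)acetate in germacrane numbering (C3 and C6 cis on C4=C5) | C1[C@]2(C)O[C@@H]2/C=C\C(CO[Si](C)(C)C(C)(C)C)=C/[C@H](OC(=O)CP(=O)(OCC)OCC)[C@H]2O[C@H]12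
F6 | step 14 | diethyl [(1R,6S,7R,8R,10S)-15-(tert-butyldimethylsilyloxy)-1,10-epoxy-8-hydroxygermacra-2Z,4-dien-12,6-olid-11-yl]phosphonate | CCOP(=O)(OCC)C1C(=O)O[C@H]2/C=C(CO[Si](C)(C)C(C)(C)C)\C=C/[C@H]3O[C@@]3(C)C[C@@H](O)[C@@H]12
F7 | step 15 | diethyl [(1R,6S,7R,8R,10S)-8-angeloyloxy-1,10-epoxy-15-hydroxygermacra-2Z,4-dien-12,6-olid-11-yl]phosphonate | CCOP(=O)(OCC)C1C(=O)O[C@H]2/C=C(CO)\C=C/[C@H]3O[C@@]3(C)C[C@@H](OC(=O)/C(C)=C\C)[C@@H]12
F8 | step 15 | diethyl [(1R,6S,7R,8R,10S)-8-angeloyloxy-1,10-epoxy-15-oxogermacra-2Z,4-dien-12,6-olid-11-yl]phosphonate | CCOP(=O)(OCC)C1C(=O)O[C@H]2/C=C(C=O)\C=C/[C@H]3O[C@@]3(C)C[C@@H](OC(=O)/C(C)=C\C)[C@@H]12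
F9 | step 15 | diethyl [(1R,2S,3S,6S,7R,8R,10S)-8-angeloyloxy-1,10:2,3-diepoxy-15-oxogermacr-4-en-12,6-olid-11-yl]phosphonate | CCOP(=O)(OCC)C1C(=O)O[C@H]2/C=C(/C=O)[C@@H]3O[C@@H]3[C@H]3O[C@@]3(C)C[C@@H](OC(=O)/C(C)=C\C)[C@@H]12
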